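**Retrosynthetic overview**
1. Last step: global O-demethylation; all ten phenols are carried as methyl ethers.
2. Ring A–O–ring B ether: Ullmann C–O coupling of a ring B phenol with 2-iodo-1,3,5-trimethoxybenzene; that phenol comes from a ring B aldehyde by Baeyer–Villiger oxidation.
3. Ring B–O–ring C ether: Ullmann C–O coupling of the ring C–D biaryl phenol with 2-bromo-3,5-dimethoxybenzaldehyde; the formyl group activates the bromide and marks the later oxygen.
4. Key C–C bond (ring C–ring D, made first): 3,5-dimethoxyphenol reacts as the natural carbon nucleophile, and 1,3,5-trimethoxybenzene is turned by C–H plumbation into an aryl cation equivalent. Ligand coupling in the same flask joins the two unfunctionalised arenes ortho to the OH that later becomes the ether oxygen to ring B.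
5. No ring is constructed; all four benzene rings are bought. Order of assembly: D+C, then B, then A.

Assumption: the target has no stereocentre and no stereogenic axis (ring D is symmetric about the biaryl bond), so there is no enantiomer to control and the route makes the one achiral compound.

**Step 1**
Reactants: 1 1,3,5-trimethoxybenzene; 2 3,5-dimethoxyphenol
Product: 4 3,5-dimethoxy-2-(2,4,6-trimethoxyphenyl)phenol, via 2,4,6-trimethoxyphenyllead triacetate 3 (not isolated)
Conditions: Pb(OAc)4 (1.0 equiv), 1 (1.1 equiv), CHCl3, rt, dark, 2 h; then 2 (2.0 equiv), pyridine (3 equiv), 60 °C, 12 h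
Reagents that add atoms: none
Why: Electrophilic C–H plumbation of the very electron-rich arene 1 gives the aryl cation equivalent 3, which exchanges an acetate for the phenoxide of 2 and delivers the aryl group to the ortho carbon only (Pinhey–Barton ligand coupling at tetravalent lead), so the tetra-ortho-oxygenated biaryl forms next to the free OH; no stereocentre is formed.

**Step 2**
Reactants: 4 3,5-dimethoxy-2-(2,4,6-trimethoxyphenyl)phenol; 5 2-bromo-3,5-dimethoxybenzaldehyde
Product: 6 3,5-dimethoxy-2-[3,5-dimethoxy-2-(2,4,6-trimethoxyphenyl)phenoxy]benzaldehyde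
Conditions: CuI (20 mol%), picolinic acid (40 mol%), K3PO4 (2 equiv), 5 (1.2 equiv), DMSO, 90 °C, Ar
Reagents that add atoms: none
Why: Ullmann-type C–O coupling in which the ortho-formyl group accelerates copper insertion into the hindered C–Br bond; the non-enolisable aldehyde and the methyl ethers are inert to phosphate base.

**Step 3**
Reactants: 6 3,5-dimethoxy-2-[3,5-dimethoxy-2-(2,4,6-trimethoxyphenyl)phenoxy]benzaldehyde
Product: 8 3,5-dimethoxy-2-[3,5-dimethoxy-2-(2,4,6-trimethoxyphenyl)phenoxy]phenol, via aryl formate 7 (not isolated)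
Conditions: mCPBA (1.2 equiv), CH2Cl2, 0 °C to rt; then K2CO3 (0.2 equiv), MeOH, rt
Reagents that add atoms: mCPBA, OOC(=O)c1cccc(Cl)c1
Why: Baeyer–Villiger (Dakin-type) oxidation in which the ortho-aryloxy donor favours aryl over hydride migration, followed by methanolysis of the formate; a small excess of peracid at low temperature spares the trimethoxyaryl rings.

**Step 4**
Reactants: 8 3,5-dimethoxy-2-[3,5-dimethoxy-2-(2,4,6-trimethoxyphenyl)phenoxy]phenol; 9 2-iodo-1,3,5-trimethoxybenzene
Product: 10 1,5-dimethoxy-2-[3,5-dimethoxy-2-(2,4,6-trimethoxyphenyl)phenoxy]-3-(2,4,6-trimethoxyphenoxy)benzene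
Conditions: CuI (20 mol%), picolinic acid (40 mol%), K3PO4 (2 equiv), 9 (1.5 equiv), DMSO, 110 °C, Ar
Reagents that add atoms: none
Why: Ullmann diaryl ether synthesis with the picolinic acid ligand system developed for ortho,ortho-disubstituted aryl iodides; 8 has a single free OH, so only one ether can form.

**Step 5**
Reactants: 10 decamethyl ether of the target
Product: 11 target
Conditions: BBr3 (20 equiv), CH2Cl2, −78 °C to rt, Ar, 24 h; then H2O, 0 °C; reversed-phase chromatography with degassed solvents
Reagents that add atoms: none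
Why: Lewis-acid cleavage of all ten aryl methyl ethers (BBr3 demethylation) leaves the diaryl ether and biaryl bonds intact at room temperature; there is no stereocentre to disturb.

**Compound list**
1 | 1,3,5-trimethoxybenzene | COc1cc(OC)cc(OC)c1 | starting material
2 | 3,5-dimethoxyphenol | COc1cc(O)cc(OC)c1 | starting material
3 | 2,4,6-trimethoxyphenyllead triacetate | COc1cc(OC)c(c(OC)c1)[Pb](OC(C)=O)(OC(C)=O)OC(C)=O | intermediate
4 | 3,5-dimethoxy-2-(2,4,6-trimethoxyphenyl)phenol (2',4,4',6,6'-pentamethoxybiphenyl-2-ol) | COc1cc(O)c(c(OC)c1)-c1c(OC)cc(OC)cc1OC | intermediate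
5 | 2-bromo-3,5-dimethoxybenzaldehyde | COc1cc(C=O)c(Br)c(OC)c1 | starting material
6 | 3,5-dimethoxy-2-[3,5-dimethoxy-2-(2,4,6-trimethoxyphenyl)phenoxy]benzaldehyde | COc1cc(C=O)c(Oc2cc(OC)cc(OC)c2-c2c(OC)cc(OC)cc2OC)c(OC)c1 | intermediate
7 | 3,5-dimethoxy-2-[3,5-dimethoxy-2-(2,4,6-trimethoxyphenyl)phenoxy]phenyl formate | COc1cc(OC=O)c(Oc2cc(OC)cc(OC)c2-c2c(OC)cc(OC)cc2OC)c(OC)c1 | intermediate
8 | 3,5-dimethoxy-2-[3,5-dimethoxy-2-(2,4,6-trimethoxyphenyl)phenoxy]phenol | COc1cc(O)c(Oc2cc(OC)cc(OC)c2-c2c(OC)cc(OC)cc2OC)c(OC)c1 | intermediate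
9 | 2-iodo-1,3,5-trimethoxybenzene | COc1cc(OC)c(I)c(OC)c1 | starting material
10 | decamethyl ether of the target | COc1cc(OC)c(Oc2cc(OC)cc(OC)c2Oc2cc(OC)cc(OC)c2-c2c(OC)cc(OC)cc2OC)c(OC)c1 | intermediate
11 | target | Oc1cc(O)c(Oc2cc(O)cc(O)c2Oc2cc(O)cc(O)c2-c2c(O)cc(O)cc2O)c(O)c1 | target

**Total step count:** 5
**Longest linear sequence:** 5 steps (1 → 4 → 6 → 8 → 10 → 11)

**Steps most likely to fail**

Step 1 (key biaryl formation). The risks are 2,6-diarylation of 2, oxidation of the phenol by leftover tetravalent lead, and slow ligand coupling because four ortho oxygen groups crowd the new bond. The fallback keeps the aryl cation idea but carries it on pentavalent bismuth. It sets out from 1: lithiation with n-BuLi in THF gives 2,4,6-trimethoxyphenyllithium F1, which with BiCl3 (0.33 equiv) gives tris(2,4,6-trimethoxyphenyl)bismuthane F2. SO2Cl2 in CH2Cl2 at −78 °C oxidises this to dichlorotris(2,4,6-trimethoxyphenyl)bismuth F3. F3 with 2 and 2-tert-butyl-1,1,3,3-tetramethylguanidine in THF transfers one aryl group to the ortho carbon of the phenoxide (Barton-type ligand coupling) and comes back to the route at 4.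

Step 4 (ether to ring A). The iodide 9 is electron-rich and flanked by two methoxy groups, so copper insertion may be too slow and 9 may simply lose iodine. The fallback builds ring A the way ring B was built. It sets out from 8, which is coupled with a second portion of 5 under the conditions of step 2 to give 3,5-dimethoxy-2-{3,5-dimethoxy-2-[3,5-dimethoxy-2-(2,4,6-trimethoxyphenyl)phenoxy]phenoxy}benzaldehyde F4. Baeyer–Villiger oxidation with mCPBA gives the corresponding aryl formate F5, and methanolysis gives 3,5-dimethoxy-2-{3,5-dimethoxy-2-[3,5-dimethoxy-2-(2,4,6-trimethoxyphenyl)phenoxy]phenoxy}phenol F6. Ring A of F6 already has the 2,4,6-trioxygenation pattern with one free OH, so BBr3 cleavage of its nine methyl ethers comes back to the route directly at 11, bypassing 10.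

Step 5 (tenfold demethylation). The risks are incomplete cleavage and air oxidation of the free polyphenol during isolation. The fallback changes the isolation strategy to capture and release. It sets out from 10: after the BBr3 treatment the crude polyphenol is not purified but acetylated in the same flask (Ac2O, pyridine, rt) to the target's decaacetate F7. This is stable to air and silica and can be separated from under-demethylated material. Acid methanolysis of F7 (HCl in degassed MeOH, rt, Ar) then comes back to the route at 11.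

**Further compounds**
F1 | step 1 | 2,4,6-trimethoxyphenyllithium | [Li]c1c(OC)cc(OC)cc1OC
F2 | step 1 | tris(2,4,6-trimethoxyphenyl)bismuthane | COc1cc(OC)c(c(OC)c1)[Bi](c1c(OC)cc(OC)cc1OC)c1c(OC)cc(OC)cc1OC
F3 | step 1 | dichlorotris(2,4,6-trimethoxyphenyl)bismuth | COc1cc(OC)c(c(OC)c1)[Bi](Cl)(Cl)(c1c(OC)cc(OC)cc1OC)c1c(OC)cc(OC)cc1OC
F4 | step 4 | 3,5-dimethoxy-2-{3,5-dimethoxy-2-[3,5-dimethoxy-2-(2,4,6-trimethoxyphenyl)phenoxy]phenoxy}benzaldehyde | COc1cc(C=O)c(Oc2cc(OC)cc(OC)c2Oc2cc(OC)cc(OC)c2-c2c(OC)cc(OC)cc2OC)c(OC)c1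
F5 | step 4 | 3,5-dimethoxy-2-{3,5-dimethoxy-2-[3,5-dimethoxy-2-(2,4,6-trimethoxyphenyl)phenoxy]phenoxy}phenyl formate | COc1cc(OC=O)c(Oc2cc(OC)cc(OC)c2Oc2cc(OC)cc(OC)c2-c2c(OC)cc(OC)cc2OC)c(OC)c1
F6 | step 4 | 3,5-dimethoxy-2-{3,5-dimethoxy-2-[3,5-dimethoxy-2-(2,4,6-trimethoxyphenyl)phenoxy]phenoxy}phenol | COc1cc(O)c(Oc2cc(OC)cc(OC)c2Oc2cc(OC)cc(OC)c2-c2c(OC)cc(OC)cc2OC)c(OC)c1
F7 | step 5 | decaacetate of the target | CC(=O)Oc1cc(OC(C)=O)c(Oc2cc(OC(C)=O)cc(OC(C)=O)c2Oc2cc(OC(C)=O)cc(OC(C)=O)c2-c2c(OC(C)=O)cc(OC(C)=O)cc2OC(C)=O)c(OC(C)=O)c1
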